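(Readings and results stem from a simulated flask for an exercise, and the scatter is random.)

The E left in amber at the end of its feed, 65.0% of the charge at 30.0 min, was where I started, because it gives one rate constant for the whole set.

| setting | amber | eta | zeta | delta | beta | gamma | theta |
|---|---|---|---|---|---|---|---|
| E | 0.44 M | 0.40 M | 0.80 M | 0.25 M | 0.25 M | 0.10 M | 0.40 M |
| D | 0.40 M (fed, over 30 min) | 0.400 M (fed, over 30 min) | 0.200 M (fed, over 30 min) | 0.100 M (fed, over 10 min) | 0.200 M (fed, over 100 min) | 0.400 M (fed, over 60 min) | 0.100 M (fed, over 20 min) |
| remark | run made earlier; the fed solution adds 0.50 times the starting volume | the fed solution adds 0.50 times the starting volume | the fed solution adds 0.50 times the starting volume | the fed solution adds 0.50 times the starting volume | the fed solution adds 0.50 times the starting volume | the fed solution adds 0.50 times the starting volume | the fed solution adds 0.50 times the starting volume |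
| time |  | 2.5 h | 2.5 h | 2.5 h | 2.5 h | 2.5 h | 2.5 h |

- amber (time / min: J / %, E / %): 8.00: 3.1, 96.6; 12.0: 6.4, 92.7; 20.0: 11.8, 80.1; 30.0: 20.1, 65.0; 50.0: 20.7, 42.2; 90.0: 19.7, 24.1

(standard deviation of a reading: 1 percentage point)

- a species is counted by the E in it: one G counts as two
- charges are per starting volume, the dose included; the dosed solution carries all of it
- steps thought possible: E + D -> J; D + J -> X; D + X -> L; E + J -> G

1. the flasks put in order of amount of J, in percent of the E charged, best first, at 2.5 h (eta / zeta / delta / beta / gamma / theta)
2. the amount of J, in percent of the E charged of the flask you put first, at 2.5 h
3. the amount of J, in percent of the E charged of the flask you put last, at 2.5 h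

Counted with none of it spent, the D fed to amber reaches 0.267 M at the end of the feed; that is a ceiling, since some of it reacts on the way, and I took half of it, 0.133 M, as a rough mean over the feed. With c(D) held at that mean, E decays pseudo-first-order, and the amber reading gives k of about 0.108 /M/min, a reading with its scatter.

For gamma I assumed one D spent per E charged at mid-run, which puts c(D) after the feed at 0.200 M. I counted the feed as if it all arrived at mid-feed, which leaves 120 min of contact. That gives 2.58, the exposure: rate constant times mean c(D) times time, counted in time constants of E.

I then built gamma up one step at a time. With E + D -> J alone, E falls to exp(-x), 7.54% of the charge, and J holds the other 92.5%. Adding D + J -> X, with the same k assumed because amber cannot separate the two, makes J equal x·exp(-x), or 19.5%, already past the peak of 36.8% that stands at an exposure of one.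

Adding E + J -> G splits the loss of J in the ratio c(E) to c(D). In gamma the charge of E over the final volume, 0.0667 M, is a third of my mean c(D), so this step takes its part of J there, but I did not reckon it in, and my number stands without it. The same formula on amber gives 28.0% at the end of its feed against 20.1% read, and I put that gap down to this step, since E is plentiful there. D + X -> L takes no J and acts through c(D), so it belongs to the error of the mean.

Gamma has the highest ratio of D to E among the flasks, so I put it first. In zeta E outweighs D, so the E + J step takes over and J stays low.

The forecast gave gamma > beta > eta > delta > theta > zeta, with 19% for the first flask and 1% for the last, and it added: “Gamma versus beta is close.”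

The simulation gave gamma > beta > eta > delta > theta > zeta, with 21.6% in gamma and 0.598% in zeta, against 19.5% from the exposure, which stands without the E + J step, though G held 19.0% of the E in gamma at 2.50 h.

    E + D → J (k = 0.105 /M/min)
    D + J → X (k = 0.0812 /M/min)
    D + X → L (k = 0.181 /M/min)
    E + J → G (k = 0.116 /M/min)

The half-life of J in gamma by the making of X alone, with the whole D charge counted at once, was 0.36 h, short against 2.5 h. Gamma read at 1.5 h has the smaller exposure 1.29, for which x·exp(-x) gives 35.5%, and that flask held 33.1%.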